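## Structural features

Kazinol E is a (2S)-flavan: ring A is fused to the dihydropyran ring C through C4a and C8a, and ring B is attached to C2 through C1′. Ring A carries the C7 hydroxyl and, ortho to it at C6, a 1,1-dimethylallyl (2-methylbut-3-en-2-yl) group whose quaternary carbon is bonded directly to the arene. Ring B has five contiguous substituents: the bond to C2, prenyl groups at C2′ and C3′, and a catechol at C4′/C5′. C2 is the only stereocentre, so no stereocentres stand next to each other, and neither C3 nor C4 carries a group that could relay asymmetry; C2 must be set by a reagent. The fragile parts are the air-sensitive catechol, the two ortho-alkenylphenol pairs (C3′ prenyl with O4′, C6 dimethylallyl with O7), which cyclise under acid, and the C2–O1 benzylic ether, which can open through a quinone methide once O4′ is free. The real difficulty is the combination of a crowded ring B, a reverse-prenyl group at C6 and an isolated stereocentre in a molecule that tolerates neither strong acid nor hydrogenation. The key step uses the fact that C2 is a carbinol-level carbon between C1′ of ring B and the C3 methylene: it is the carbonyl carbon of a ring B benzaldehyde, and C3–C4–ring A is a 2-arylethyl nucleophile.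

## Logic of the disconnections

**24 to 22.** The two acetal C–O bonds on O4′ and O5′ are cut last. The catechol is the most oxidation-prone part of 24, and a free O4′ hydroxyl para to C1′ would allow ring C to open at C2–O1. Keeping both oxygens masked lets every earlier step run on a base- and heat-stable ring B. The forward cleavage must not expose the ortho-alkenylphenols to strong protic acid.

**22 to 20.** The C6–C(CH3)2 bond is cut as the retron of an aromatic Claisen rearrangement, which returns the reverse-prenyl group to O7 as an ordinary prenyl ether. The quaternary benzylic carbon then costs no extra reagent, because that ether is installed in step 1 and protects O7 throughout. The forward shift must go to C6 and not to C8. It is placed after ring closure, when O1 is an ether meta to O7 that disfavours the flanked C8, and before deprotection, while O4′ is still blocked.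

**20 to 19.** The O1–C8a aryl ether bond is cut, giving an aryl bromide and the C2 alkoxide. Forming this bond at the sp2 carbon leaves the C2–O bond untouched, so the configuration passes unchanged from 19 to 20. Ring C disappears and the problem becomes an acyclic 1,3-diarylpropan-1-ol. The forward coupling must select C–Br in the presence of an allyl aryl ether, and the bromine must survive all organometallic steps before it.

**19 to 18 and 11.** The C2–C3 bond is cut. It is the one bond whose formation both joins two fragments of similar size and creates the only stereocentre. The gain is full convergence. The demands are catalyst control of the aldehyde face, tolerance of the ortho prenyl group of 18, and a nucleophile mild enough to leave the aryl bromide, the allyl ether and the acetals alone. Only one of the two alkyl groups of 11 is transferred, so 11 is used in excess and 18 is the limiting partner.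

**11 to 10 and 8.** One C–Zn bond of 11 is cut, giving the mixed ethyl(alkyl)zinc 10 and one molecule of the primary iodide 8. Since 11 holds two 2-arylethyl groups on one zinc, two molecules of 8 are needed for each molecule of 11, and the second one enters here. The forward exchange is close to thermoneutral, so it must be driven by removal of the volatile iodoethane and must end with a reagent free of ethyl–zinc bonds.

**10 back to 1, 2, 4 and 9.** The remaining C–Zn bond of 10 is cut to 8 and 9; the ring halogen is bromine so that only the side-chain iodide exchanges. The C–I bond of 8 goes back to the alcohol 7, whose C–O bond comes from anti-Markovnikov hydration of the styrene 5. The C=C bond of 5 is cut to the aldehyde 3 and the one-carbon ylide from 4, and the O–CH2 bond of 3 to 1 and 2. Each forward step must leave the aryl bromide and the trisubstituted alkene of the ether untouched.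

**18 back to 12.** Both aryl–CH2 bonds of the prenyl groups are cut to the vicinal dibromide 16 and the allyl stannane 17, which keeps the formyl group free for the key step. The acetals of 16 go back to the catechol 15. The methyl ether of 14 is cleaved at this stage because a methyl ether could not be removed at the end, and 14 comes from 12 by double bromination. The forward coupling must succeed twice at adjacent positions and deliver the linear allyl isomer.

## Other disconnections considered

**Alternative 1:** The cut is O1–C8a in a substrate that already carries the C6 1,1-dimethylallyl group. The bromo carbinol A2, (1S)-3-[2-bromo-4-(methoxymethoxy)-5-(2-methylbut-3-en-2-yl)phenyl]-1-[2,3-bis(3-methylbut-2-enyl)-4,5-bis(methoxymethoxy)phenyl]propan-1-ol, would close to A1, the (2S)-tris(methoxymethyl) ether of Kazinol E, with CuI, a phenanthroline and Cs2CO3.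
- In favour: the bond formation and its retention at C2 are the same as in step 12, so on mechanism the two plans are equal. The closure substrate has no allyl aryl ether, and the thermal rearrangement would be done on a cheap early ring A intermediate instead of on 20, which is a real advantage.
- Against: the step closes a ring but creates no stereocentre, so A2 still needs an enantioselective C2–C3 or carbonyl step. It is a re-ordering of the chosen plan, not a replacement. An early Claisen shift on a bromoarene has a bulky, electron-withdrawing bromine meta to the ether, which is expected to steer less reliably than the O1 ether does in 20. The terminal vinyl group of the dimethylallyl unit would compete in the hydroboration of the styrene, and O7 needs a third acetal.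
- Comparison: equal on the ring closure, better on where the thermal risk falls, worse on the fragment synthesis, and equal or one step longer overall.

**Alternative 2:** The cuts are C6–C(CH3)2 and C3′–CH2 together. The bis-ether A4, (2S)-2-[5-(tert-butyldimethylsilyloxy)-4-(2-methylbut-3-en-2-yloxy)-2-(3-methylbut-2-enyl)phenyl]-7-(3-methylbut-2-enyloxy)chromane, would be heated in N,N-diethylaniline to give A3, (2S)-5′-O-(tert-butyldimethylsilyl) Kazinol E, by two [3,3] shifts.
- In favour: the C3′ prenyl group is delivered to the only free ortho position of O4′, so its regiochemistry is certain. The double cross-coupling at vicinal positions (step 10), the weakest fragment step of the chosen plan, is avoided. On this point the alternative is better.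
- Against: the tertiary allyl aryl ether of A4 is hard to make (O-propargylation, then semi-hydrogenation) and ionises easily. O4′ and O5′ must be differentiated, which adds protecting-group steps. The two ethers rearrange at different rates. The first shift frees the O4′ hydroxyl while the mixture is still hot, which opens the quinone-methide route to cleavage of C2–O1 and loss of configuration; the chosen plan keeps O4′ as an acetal during heating.
- Comparison: equal at C6 (the same reaction as step 13), better at C3′, worse on stereochemical safety and on the step count of the ring B fragment.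

**Alternative 3:** The cut is C2–C1′. A chiral diene complex of monovalent rhodium, made from [RhCl(C2H4)2]2, would transfer the aryl group of the boronic acid A7, [2,3-bis(3-methylbut-2-enyl)-4,5-bis(methoxymethoxy)phenyl]boronic acid, to C2 of the chromone A6, 7-(methoxymethoxy)-6-(2-methylbut-3-en-2-yl)chromen-4-one. The product is the flavanone A5, (2S)-7-(methoxymethoxy)-6-(2-methylbut-3-en-2-yl)-2-[2,3-bis(3-methylbut-2-enyl)-4,5-bis(methoxymethoxy)phenyl]chroman-4-one.
- In favour: the metal and the ligand are both catalytic and the aryl donor is used near one equivalent. The chosen plan discards one alkyl group of 11 and uses tetravalent titanium in stoichiometric amount, so the alternative is better on atom economy. C2 is again set under reagent control.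
- Against: A7 is electron-rich and ortho-substituted, which slows transmetalation and insertion and invites protodeboronation. A5 can open by retro-oxa-Michael reaction and lose its configuration. The C4 carbonyl must then be removed in two or three further steps under conditions that spare four alkenes and the acetals. A Claisen route to A6 is unattractive because 7-allyloxychromones tend to rearrange to C8.
- Comparison: equal on the principle of stereocontrol, better on reagent economy, worse on substrate fit and on step count after the key step.

Key step: step 11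

Assumption: the (1R,2R) bis(sulfonamide) ligand is taken to direct the alkyl group to the Si face of 18, as it does with unhindered aromatic aldehydes; if the sense were opposite, the (1S,2S) ligand would be used.

Assumption: 17 and the ligand are purchased; 17 can otherwise be made from 2.

Remark: the carbinol of 19 is S and maps onto 2S of the target, because ring closure does not change the CIP order O > aryl > CH2 > H.

Remark: 10 is in fast alkyl exchange with 11 and 9, so the material carried from step 5 to step 6 is a residue of that average composition and is used at once.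

## Route

Step 1
Reactants: 1 2-bromo-4-hydroxybenzaldehyde; 2 1-bromo-3-methylbut-2-ene (prenyl bromide)
Product: 3 2-bromo-4-(3-methylbut-2-enyloxy)benzaldehyde
Conditions: K2CO3, DMF, rt
Reagents that add atoms: 1-bromo-3-methylbut-2-ene (2), CC(C)=CCBr
Why: Williamson ether synthesis; the phenoxide attacks the primary carbon of the allylic bromide, so the linear O-prenyl ether should form. This ether protects O7 and is the latent C6 substituent.

Step 2
Reactants: 3 2-bromo-4-(3-methylbut-2-enyloxy)benzaldehyde; 4 methyltriphenylphosphonium bromide
Product: 5 2-bromo-1-ethenyl-4-(3-methylbut-2-enyloxy)benzene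
Conditions: KOtBu, THF, 0 °C to rt
Reagents that add atoms: methyltriphenylphosphonium bromide (4), C[P+](c1ccccc1)(c1ccccc1)c1ccccc1.[Br-]
Why: Wittig methylenation of an aromatic aldehyde with the non-stabilised ylide; the aryl bromide and the allyl ether are inert to it.

Step 3
Reactants: 5 2-bromo-1-ethenyl-4-(3-methylbut-2-enyloxy)benzene
Product: 7 2-[2-bromo-4-(3-methylbut-2-enyloxy)phenyl]ethanol, via alkylborane 6 (not isolated)
Conditions: 9-BBN (1.1 equiv), THF, 0 °C to rt; then NaOH, H2O2, 0 °C
Reagents that add atoms: hydrogen peroxide, OO; 9-borabicyclo[3.3.1]nonane, B1C2CCCC1CCC2 (its boron stays only in 6)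
Why: Hydroboration–oxidation; the bulky borane adds anti-Markovnikov to the monosubstituted styrene much faster than to the trisubstituted alkene of the ether, and alkaline peroxide converts C–B into C–OH.

Step 4
Reactants: 7 2-[2-bromo-4-(3-methylbut-2-enyloxy)phenyl]ethanol
Product: 8 2-bromo-1-(2-iodoethyl)-4-(3-methylbut-2-enyloxy)benzene
Conditions: I2, PPh3, imidazole, CH2Cl2, 0 °C to rt
Reagents that add atoms: iodine, II
Why: Appel-type iodination; iodide displaces the alkoxyphosphonium group at the primary carbon, and the buffered medium leaves the allyl ether intact.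

Step 5
Reactants: 8 2-bromo-1-(2-iodoethyl)-4-(3-methylbut-2-enyloxy)benzene; 9 diethylzinc
Product: 10 ethyl{2-[2-bromo-4-(3-methylbut-2-enyloxy)phenyl]ethyl}zinc
Conditions: Et2Zn (1.5 equiv, neat), CuI (0.3 mol%), 50 °C; EtI and unreacted Et2Zn removed at rt/20 mmHg; residue kept under argon and used at once
Reagents that add atoms: diethylzinc (9), CC[Zn]CC
Why: Iodine–zinc exchange, a CuI-catalysed radical chain in which the primary alkyl iodide takes the place of one ethyl group on zinc and iodoethane is released. Aryl bromides do not exchange under these conditions, which is why the ring carries bromine and the chain iodine.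

Step 6
Reactants: 10 ethyl{2-[2-bromo-4-(3-methylbut-2-enyloxy)phenyl]ethyl}zinc; 8 2-bromo-1-(2-iodoethyl)-4-(3-methylbut-2-enyloxy)benzene
Product: 11 bis{2-[2-bromo-4-(3-methylbut-2-enyloxy)phenyl]ethyl}zinc
Conditions: 8 (1 equiv per Zn–Et bond, assayed by hydrolysis of an aliquot), CuI (0.3 mol%), neat, 50 °C, EtI swept out with argon; then 50 °C/0.1 mmHg (twice); residue taken up in toluene and titrated
Reagents that add atoms: 2-bromo-1-(2-iodoethyl)-4-(3-methylbut-2-enyloxy)benzene (8), ICCc1ccc(OCC=C(C)C)cc1Br
Why: Second iodine–zinc exchange by the same radical chain; the remaining ethyl group on zinc is replaced by a second 2-arylethyl group, and loss of the volatile iodoethane drives the nearly thermoneutral equilibrium. The final evacuation also removes Et2Zn formed by ligand redistribution of any leftover 10, so the reagent should be homoleptic and carry no transferable ethyl group.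

Step 7
Reactants: 12 vanillin (4-hydroxy-3-methoxybenzaldehyde)
Product: 14 2,3-dibromo-4-hydroxy-5-methoxybenzaldehyde, via 5-bromovanillin 13 (not isolated)
Conditions: Br2 (2.3 equiv), Fe powder (cat.), NaOAc, AcOH, rt to 50 °C
Reagents that add atoms: bromine, BrBr
Why: Electrophilic aromatic bromination; the first bromine enters ortho to the hydroxyl, the second, under iron catalysis, para to the methoxy group, which gives the vicinal dibromide.

Step 8
Reactants: 14 2,3-dibromo-4-hydroxy-5-methoxybenzaldehyde
Product: 15 2,3-dibromo-4,5-dihydroxybenzaldehyde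
Conditions: AlCl3, pyridine, CH2Cl2, reflux; then aq HCl
Reagents that add atoms: none
Why: Chelation-assisted O-demethylation of an ortho-hydroxyanisole; aluminium bridges the phenoxide and the methoxy oxygen and pyridine removes the methyl group by SN2 attack.

Step 9
Reactants: 15 2,3-dibromo-4,5-dihydroxybenzaldehyde
Product: 16 2,3-dibromo-4,5-bis(methoxymethoxy)benzaldehyde
Conditions: MOMCl, iPr2NEt, CH2Cl2, 0 °C to rt
Reagents that add atoms: chloromethyl methyl ether, COCCl
Why: O-alkylation of both phenols by the α-chloro ether; the small acetals add little bulk next to C3 and are stable to palladium, zinc, titanium, carbonate base and heat in the later steps.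

Step 10
Reactants: 16 2,3-dibromo-4,5-bis(methoxymethoxy)benzaldehyde; 17 tributyl(3-methylbut-2-enyl)stannane
Product: 18 2,3-bis(3-methylbut-2-enyl)-4,5-bis(methoxymethoxy)benzaldehyde
Conditions: 17 (3 equiv), Pd(PPh3)4 (10 mol%), DMF, 100 °C
Reagents that add atoms: tributyl(3-methylbut-2-enyl)stannane (17), CCCC[Sn](CCCC)(CCCC)CC=C(C)C
Why: Twofold Stille coupling; zerovalent palladium inserts first into the C2–Br bond activated by the ortho formyl group and then into C3–Br, and reductive elimination at the less substituted allyl terminus should give the linear prenyl arenes. The neutral tin reagent is not expected to add to the free aldehyde in the absence of a Lewis acid.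

Step 11
Reactants: 18 2,3-bis(3-methylbut-2-enyl)-4,5-bis(methoxymethoxy)benzaldehyde; 11 bis{2-[2-bromo-4-(3-methylbut-2-enyloxy)phenyl]ethyl}zinc
Product: 19 (1S)-3-[2-bromo-4-(3-methylbut-2-enyloxy)phenyl]-1-[2,3-bis(3-methylbut-2-enyl)-4,5-bis(methoxymethoxy)phenyl]propan-1-ol
Conditions: (1R,2R)-1,2-bis(trifluoromethanesulfonamido)cyclohexane (8 mol%), Ti(OiPr)4 (1.2 equiv), 11 (1.6 equiv), toluene, −20 °C; then sat. aq NH4Cl
Reagents that add atoms: none
Why: The ligand and Ti(OiPr)4 form a chiral titanium bis(sulfonamido) diisopropoxide that binds the aldehyde as a Lewis acid, and one 2-arylethyl group passes from zinc through an alkyltitanium species to the carbonyl carbon. The excess Ti(OiPr)4 takes up the product alkoxide and frees the catalyst. The closest known reaction type is the titanium bis(sulfonamide)-catalysed enantioselective addition of functionalised dialkylzincs, made by iodine–zinc exchange, to aromatic aldehydes. The step forms the C2–C3 bond and closes no ring. The C2 stereocentre is set by the catalyst alone: the (1R,2R) ligand should direct the alkyl group to the Si face and give the S carbinol. The step needs enantioface selectivity and chemoselectivity. Dialkylzincs add negligibly to aldehydes without the catalyst at −20 °C, 18 has only one ortho substituent (C6′ is hydrogen), and the aryl bromide, allyl ether, alkenes and acetals are inert to alkylzincs. Only one alkyl group of 11 is transferred, so 11 is in excess and must be free of Et2Zn to prevent ethyl transfer.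

Step 12
Reactants: 19 (1S)-3-[2-bromo-4-(3-methylbut-2-enyloxy)phenyl]-1-[2,3-bis(3-methylbut-2-enyl)-4,5-bis(methoxymethoxy)phenyl]propan-1-ol
Product: 20 (2S)-2-[2,3-bis(3-methylbut-2-enyl)-4,5-bis(methoxymethoxy)phenyl]-7-(3-methylbut-2-enyloxy)-3,4-dihydro-2H-chromene
Conditions: CuI (10 mol%), 3,4,7,8-tetramethyl-1,10-phenanthroline (20 mol%), Cs2CO3 (2 equiv), toluene, 110 °C
Reagents that add atoms: none
Why: Intramolecular Ullmann-type C–O coupling; the monovalent copper alkoxide inserts into the aryl–Br bond and closes the six-membered ring C. The C2–O bond is never broken, so C2 keeps its configuration.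

Step 13
Reactants: 20 (2S)-2-[2,3-bis(3-methylbut-2-enyl)-4,5-bis(methoxymethoxy)phenyl]-7-(3-methylbut-2-enyloxy)-3,4-dihydro-2H-chromene
Product: 22 (2S)-2-[2,3-bis(3-methylbut-2-enyl)-4,5-bis(methoxymethoxy)phenyl]-6-(2-methylbut-3-en-2-yl)-3,4-dihydro-2H-chromen-7-ol, via cyclohexadienone 21 (not isolated)
Conditions: N,N-diethylaniline, 190 °C, argon, sealed tube
Reagents that add atoms: none
Why: Aromatic Claisen rearrangement; the [3,3] shift inverts the allyl unit, so the O-prenyl ether gives the 1,1-dimethylallyl group, and the dienone tautomerises to the phenol. C6 is expected to be preferred because it is para to the O1 ether and unflanked, whereas C8 lies between two oxygens; the basic solvent and the acetal on O4′ protect the C2–O1 bond during heating.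

Step 14
Reactants: 22 (2S)-2-[2,3-bis(3-methylbut-2-enyl)-4,5-bis(methoxymethoxy)phenyl]-6-(2-methylbut-3-en-2-yl)-3,4-dihydro-2H-chromen-7-ol
Product: 24 Kazinol E, via tris(trimethylsilyl) ether 23 (not isolated)
Conditions: TMSOTf (6 equiv), 2,2′-bipyridyl (9 equiv), CH3CN, 0 °C to rt; then H2O, rt, degassed work-up
Reagents that add atoms: trimethylsilyl trifluoromethanesulfonate, C[Si](C)(C)OS(=O)(=O)C(F)(F)F (its silyl groups stay only in 23)
Why: Silyl triflate and bipyridyl convert aromatic methoxymethyl ethers into aryl silyl ethers, with the methoxymethyl unit captured as a pyridinium salt, and water then hydrolyses the labile aryl trimethylsilyl ethers. The excess bipyridyl scavenges triflic acid, so the ortho-alkenylphenols and the C2–O1 bond should not meet strong protic acid.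

## Compound list

1 | 2-bromo-4-hydroxybenzaldehyde | O=Cc1ccc(O)cc1Br | starting material
2 | 1-bromo-3-methylbut-2-ene (prenyl bromide) | CC(C)=CCBr | starting material
3 | 2-bromo-4-(3-methylbut-2-enyloxy)benzaldehyde | O=Cc1ccc(OCC=C(C)C)cc1Br | intermediate
4 | methyltriphenylphosphonium bromide | C[P+](c1ccccc1)(c1ccccc1)c1ccccc1.[Br-] | starting material
5 | 2-bromo-1-ethenyl-4-(3-methylbut-2-enyloxy)benzene | C=Cc1ccc(OCC=C(C)C)cc1Br | intermediate
6 | 9-{2-[2-bromo-4-(3-methylbut-2-enyloxy)phenyl]ethyl}-9-borabicyclo[3.3.1]nonane | CC(C)=CCOc1ccc(CCB2C3CCCC2CCC3)c(Br)c1 | intermediate (not isolated)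
7 | 2-[2-bromo-4-(3-methylbut-2-enyloxy)phenyl]ethanol | OCCc1ccc(OCC=C(C)C)cc1Br | intermediate
8 | 2-bromo-1-(2-iodoethyl)-4-(3-methylbut-2-enyloxy)benzene | ICCc1ccc(OCC=C(C)C)cc1Br | intermediate
9 | diethylzinc | CC[Zn]CC | starting material
10 | ethyl{2-[2-bromo-4-(3-methylbut-2-enyloxy)phenyl]ethyl}zinc | CC[Zn]CCc1ccc(OCC=C(C)C)cc1Br | intermediate
11 | bis{2-[2-bromo-4-(3-methylbut-2-enyloxy)phenyl]ethyl}zinc | [Zn](CCc1ccc(OCC=C(C)C)cc1Br)CCc1ccc(OCC=C(C)C)cc1Br | intermediate
12 | vanillin (4-hydroxy-3-methoxybenzaldehyde) | COc1cc(C=O)ccc1O | starting material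
13 | 5-bromovanillin (3-bromo-4-hydroxy-5-methoxybenzaldehyde) | COc1cc(C=O)cc(Br)c1O | intermediate (not isolated)
14 | 2,3-dibromo-4-hydroxy-5-methoxybenzaldehyde | COc1cc(C=O)c(Br)c(Br)c1O | intermediate
15 | 2,3-dibromo-4,5-dihydroxybenzaldehyde | O=Cc1cc(O)c(O)c(Br)c1Br | intermediate
16 | 2,3-dibromo-4,5-bis(methoxymethoxy)benzaldehyde | O=Cc1cc(OCOC)c(OCOC)c(Br)c1Br | intermediate
17 | tributyl(3-methylbut-2-enyl)stannane | CCCC[Sn](CCCC)(CCCC)CC=C(C)C | starting material
18 | 2,3-bis(3-methylbut-2-enyl)-4,5-bis(methoxymethoxy)benzaldehyde | O=Cc1cc(OCOC)c(OCOC)c(CC=C(C)C)c1CC=C(C)C | intermediate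
19 | (1S)-3-[2-bromo-4-(3-methylbut-2-enyloxy)phenyl]-1-[2,3-bis(3-methylbut-2-enyl)-4,5-bis(methoxymethoxy)phenyl]propan-1-ol | O[C@H](c1cc(OCOC)c(OCOC)c(CC=C(C)C)c1CC=C(C)C)CCc1ccc(OCC=C(C)C)cc1Br | intermediate
20 | (2S)-2-[2,3-bis(3-methylbut-2-enyl)-4,5-bis(methoxymethoxy)phenyl]-7-(3-methylbut-2-enyloxy)-3,4-dihydro-2H-chromene | CC(C)=CCOc1ccc2c(c1)O[C@H](c1cc(OCOC)c(OCOC)c(CC=C(C)C)c1CC=C(C)C)CC2 | intermediate
21 | (2S)-2-[2,3-bis(3-methylbut-2-enyl)-4,5-bis(methoxymethoxy)phenyl]-6-(2-methylbut-3-en-2-yl)-3,4-dihydro-2H-chromen-7(6H)-one, both epimers at C6 | C=CC(C)(C)C1C=C2C(=CC1=O)O[C@H](c1cc(OCOC)c(OCOC)c(CC=C(C)C)c1CC=C(C)C)CC2 | intermediate (not isolated)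
22 | (2S)-2-[2,3-bis(3-methylbut-2-enyl)-4,5-bis(methoxymethoxy)phenyl]-6-(2-methylbut-3-en-2-yl)-3,4-dihydro-2H-chromen-7-ol | C=CC(C)(C)c1cc2c(cc1O)O[C@H](c1cc(OCOC)c(OCOC)c(CC=C(C)C)c1CC=C(C)C)CC2 | intermediate
23 | (2S)-tris(trimethylsilyl) ether of Kazinol E | C=CC(C)(C)c1cc2c(cc1O[Si](C)(C)C)O[C@H](c1cc(O[Si](C)(C)C)c(O[Si](C)(C)C)c(CC=C(C)C)c1CC=C(C)C)CC2 | intermediate (not isolated)
24 | Kazinol E, (2S)-2-[4,5-dihydroxy-2,3-bis(3-methylbut-2-enyl)phenyl]-6-(2-methylbut-3-en-2-yl)-3,4-dihydro-2H-chromen-7-ol | C=CC(C)(C)c1cc2c(cc1O)O[C@H](c1cc(O)c(O)c(CC=C(C)C)c1CC=C(C)C)CC2 | target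

## Step count and weak points

Total: 14 steps. Longest linear sequence: 10 steps (steps 1 to 6, then 11 to 14, from 1). The ring B branch is 4 steps (7 to 10) and joins at step 11.

**Step 11 (key step).** The aldehyde is electron-rich (oxygen para to the formyl group) and twisted by the ortho prenyl group, so alkyl transfer may be slow and facial selectivity may fall short. Ethyl transfer from residual ethyl–zinc bonds and loss of the second arylethyl group on work-up further reduce efficiency. Fallback: 19 of insufficient enantiomeric purity (if necessary made from 18 and 11 with Ti(OiPr)4 and no ligand) is oxidised with Dess–Martin periodinane and NaHCO3 in CH2Cl2 to 3-[2-bromo-4-(3-methylbut-2-enyloxy)phenyl]-1-[2,3-bis(3-methylbut-2-enyl)-4,5-bis(methoxymethoxy)phenyl]propan-1-one F1. Asymmetric transfer hydrogenation of this ketone with RuCl[(S,S)-TsDPEN](p-cymene) in HCO2H/Et3N should return 19, since the ruthenium hydride distinguishes aryl from alkyl and leaves isolated alkenes and the aryl bromide alone.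

**Step 10.** After the first coupling the remaining bromide is flanked by a prenyl group and an acetal oxygen, so oxidative addition may stall at the mono-coupled stage or end in reduction of the C–Br bond. Allyl transposition during reductive elimination would give the branched isomer, and palladium-mediated allyl transfer to the free formyl group cannot be excluded. Fallback: 16 is converted with trimethyl orthoformate and catalytic pyridinium p-toluenesulfonate in methanol into 2,3-dibromo-1-(dimethoxymethyl)-4,5-bis(methoxymethoxy)benzene F2, which no longer reacts with allyl metal reagents at the carbonyl. Suzuki–Miyaura coupling of this acetal with 4,4,5,5-tetramethyl-2-(3-methylbut-2-enyl)-1,3,2-dioxaborolane, catalysed by PdCl2(IPent)(3-chloropyridine) (IPent = 1,3-bis[2,6-di(pentan-3-yl)phenyl]imidazol-2-ylidene) with aqueous KOH in THF at 70 °C, should give 1-(dimethoxymethyl)-4,5-bis(methoxymethoxy)-2,3-bis(3-methylbut-2-enyl)benzene F3; the bulky carbene ligand favours the linear isomer and hindered bromides. Hydrolysis in wet acetone with catalytic pyridinium p-toluenesulfonate returns 18.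

**Step 13.** The shift may go partly to C8, the prenyl group may be lost thermally as isoprene, and the liberated ortho-(1,1-dimethylallyl)phenol may react further at 190 °C (abnormal Claisen rearrangement through a spirocyclopropyl dienone, or cyclisation onto the vinyl group). Fallback: 20 is heated in N,N-diethylaniline containing acetic anhydride at 190 °C in a sealed vessel, so that the phenol is acetylated as it forms and removed from these pathways. This gives (2S)-2-[2,3-bis(3-methylbut-2-enyl)-4,5-bis(methoxymethoxy)phenyl]-6-(2-methylbut-3-en-2-yl)-3,4-dihydro-2H-chromen-7-yl acetate F4, and methanolysis with K2CO3 in MeOH at rt returns 22.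

**Step 12.** The aryl bromide is electron-rich and ortho-alkylated, so its reaction with the copper alkoxide may be sluggish; the benzylic alkoxide may be oxidised to the ketone or the C–Br bond reduced. Fallback: ring C is closed at O1–C2 with inversion instead, starting from the enantiomeric carbinol. Step 11 is run on 18 and 11 with the (1S,2S) ligand to give (1R)-3-[2-bromo-4-(3-methylbut-2-enyloxy)phenyl]-1-[2,3-bis(3-methylbut-2-enyl)-4,5-bis(methoxymethoxy)phenyl]propan-1-ol F5. Miyaura borylation (B2pin2, PdCl2(dppf), KOAc, dioxane, 80 °C) then gives (1R)-1-[2,3-bis(3-methylbut-2-enyl)-4,5-bis(methoxymethoxy)phenyl]-3-[4-(3-methylbut-2-enyloxy)-2-(4,4,5,5-tetramethyl-1,3,2-dioxaborolan-2-yl)phenyl]propan-1-ol F6, and oxidation with NaBO3 in THF/H2O gives 2-{(3R)-3-[2,3-bis(3-methylbut-2-enyl)-4,5-bis(methoxymethoxy)phenyl]-3-hydroxypropyl}-5-(3-methylbut-2-enyloxy)phenol F7. Mitsunobu cyclisation (PPh3, diisopropyl azodicarboxylate, toluene, 0 °C) should then give 20 by SN2 displacement with inversion. The electron-rich benzylic carbinol can ionise, so this closure carries its own risk of partial loss of configuration and is run cold in a non-polar solvent.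

**Step 14.** If bipyridyl is deficient, triflic acid can trigger cyclisation of a phenol onto the C3′ prenyl or C6 dimethylallyl group or ionisation at C2. The acetal on O4′, flanked by a prenyl group and the neighbouring acetal, may be cleaved incompletely, and the catechol may oxidise during work-up. Fallback: the unmasking is split into two operations so that the free phenols never meet an acidic aqueous phase. 22 is treated with triethylsilyl trifluoromethanesulfonate and 2,2′-bipyridyl in CH2Cl2, which should convert the aryl acetals and the phenol directly into the isolable (2S)-tris(triethylsilyl) ether of Kazinol E F8. Desilylation with Bu4NF buffered with acetic acid in THF at 0 °C then gives 24.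

**Step 6.** The second exchange may stop short, because the equilibrium between two primary alkyl groups is nearly balanced and only the loss of iodoethane drives it; unreacted iodide and surviving ethyl–zinc bonds would lower the titre and allow ethyl transfer in step 11. Fallback: boron–zinc exchange in place of iodine–zinc exchange, setting out from 5. Hydroboration of 5 with diethylborane (from Et3B and BH3·SMe2, 1.0 equiv, 0 °C) should give diethyl{2-[2-bromo-4-(3-methylbut-2-enyloxy)phenyl]ethyl}borane F9. Treatment of this borane with neat Et2Zn at 0 °C and removal of Et3B and surplus Et2Zn under vacuum should give 11 directly. This bypasses 7, 8 and 10, but it relies on the small borane reacting with the styrene faster than with the trisubstituted alkene of the ether.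

## Further compounds

F1 | step 11 | 3-[2-bromo-4-(3-methylbut-2-enyloxy)phenyl]-1-[2,3-bis(3-methylbut-2-enyl)-4,5-bis(methoxymethoxy)phenyl]propan-1-one | O=C(c1cc(OCOC)c(OCOC)c(CC=C(C)C)c1CC=C(C)C)CCc1ccc(OCC=C(C)C)cc1Br
F2 | step 10 | 2,3-dibromo-1-(dimethoxymethyl)-4,5-bis(methoxymethoxy)benzene | COC(OC)c1cc(OCOC)c(OCOC)c(Br)c1Br
F3 | step 10 | 1-(dimethoxymethyl)-4,5-bis(methoxymethoxy)-2,3-bis(3-methylbut-2-enyl)benzene | COC(OC)c1cc(OCOC)c(OCOC)c(CC=C(C)C)c1CC=C(C)C
F4 | step 13 | (2S)-2-[2,3-bis(3-methylbut-2-enyl)-4,5-bis(methoxymethoxy)phenyl]-6-(2-methylbut-3-en-2-yl)-3,4-dihydro-2H-chromen-7-yl acetate | C=CC(C)(C)c1cc2c(cc1OC(C)=O)O[C@H](c1cc(OCOC)c(OCOC)c(CC=C(C)C)c1CC=C(C)C)CC2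
F5 | step 12 | (1R)-3-[2-bromo-4-(3-methylbut-2-enyloxy)phenyl]-1-[2,3-bis(3-methylbut-2-enyl)-4,5-bis(methoxymethoxy)phenyl]propan-1-ol | O[C@@H](c1cc(OCOC)c(OCOC)c(CC=C(C)C)c1CC=C(C)C)CCc1ccc(OCC=C(C)C)cc1Br
F6 | step 12 | (1R)-1-[2,3-bis(3-methylbut-2-enyl)-4,5-bis(methoxymethoxy)phenyl]-3-[4-(3-methylbut-2-enyloxy)-2-(4,4,5,5-tetramethyl-1,3,2-dioxaborolan-2-yl)phenyl]propan-1-ol | O[C@@H](c1cc(OCOC)c(OCOC)c(CC=C(C)C)c1CC=C(C)C)CCc1ccc(OCC=C(C)C)cc1B1OC(C)(C)C(C)(C)O1
F7 | step 12 | 2-{(3R)-3-[2,3-bis(3-methylbut-2-enyl)-4,5-bis(methoxymethoxy)phenyl]-3-hydroxypropyl}-5-(3-methylbut-2-enyloxy)phenol | O[C@@H](c1cc(OCOC)c(OCOC)c(CC=C(C)C)c1CC=C(C)C)CCc1ccc(OCC=C(C)C)cc1O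
F8 | step 14 | (2S)-tris(triethylsilyl) ether of Kazinol E | C=CC(C)(C)c1cc2c(cc1O[Si](CC)(CC)CC)O[C@H](c1cc(O[Si](CC)(CC)CC)c(O[Si](CC)(CC)CC)c(CC=C(C)C)c1CC=C(C)C)CC2
F9 | step 6 | diethyl{2-[2-bromo-4-(3-methylbut-2-enyloxy)phenyl]ethyl}borane | CCB(CC)CCc1ccc(OCC=C(C)C)cc1Br
A1 | alternative 1 | (2S)-tris(methoxymethyl) ether of Kazinol E | C=CC(C)(C)c1cc2c(cc1OCOC)O[C@H](c1cc(OCOC)c(OCOC)c(CC=C(C)C)c1CC=C(C)C)CC2
A2 | alternative 1 | (1S)-3-[2-bromo-4-(methoxymethoxy)-5-(2-methylbut-3-en-2-yl)phenyl]-1-[2,3-bis(3-methylbut-2-enyl)-4,5-bis(methoxymethoxy)phenyl]propan-1-ol | O[C@H](c1cc(OCOC)c(OCOC)c(CC=C(C)C)c1CC=C(C)C)CCc1cc(C(C)(C)C=C)c(OCOC)cc1Br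
A3 | alternative 2 | (2S)-5′-O-(tert-butyldimethylsilyl) Kazinol E | C=CC(C)(C)c1cc2c(cc1O)O[C@H](c1cc(O[Si](C)(C)C(C)(C)C)c(O)c(CC=C(C)C)c1CC=C(C)C)CC2
A4 | alternative 2 | (2S)-2-[5-(tert-butyldimethylsilyloxy)-4-(2-methylbut-3-en-2-yloxy)-2-(3-methylbut-2-enyl)phenyl]-7-(3-methylbut-2-enyloxy)chromane | CC(C)=CCOc1ccc2c(c1)O[C@H](c1cc(O[Si](C)(C)C(C)(C)C)c(OC(C)(C)C=C)cc1CC=C(C)C)CC2
A5 | alternative 3 | (2S)-7-(methoxymethoxy)-6-(2-methylbut-3-en-2-yl)-2-[2,3-bis(3-methylbut-2-enyl)-4,5-bis(methoxymethoxy)phenyl]chroman-4-one | C=CC(C)(C)c1cc2c(cc1OCOC)O[C@H](c1cc(OCOC)c(OCOC)c(CC=C(C)C)c1CC=C(C)C)CC2=O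
A6 | alternative 3 | 7-(methoxymethoxy)-6-(2-methylbut-3-en-2-yl)chromen-4-one | O=c1ccoc2cc(OCOC)c(C(C)(C)C=C)cc12
A7 | alternative 3 | [2,3-bis(3-methylbut-2-enyl)-4,5-bis(methoxymethoxy)phenyl]boronic acid | OB(O)c1cc(OCOC)c(OCOC)c(CC=C(C)C)c1CC=C(C)C
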